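## Analysis of the target

Gnetumontanin B is a stilbene trimer made of two 2,3-diaryl-2,3-dihydrobenzofurans joined only by the single bond C2–C7'. The outer ring (O1, C2, C3, C3a–C7a) is fused to a resorcinol nucleus carrying the free 4-OH and, at C6, the (E)-4-hydroxystyryl group. The inner ring (primed atoms) carries 4'-OH, a 2,4-dihydroxyphenyl group at C2' and a 3,5-dihydroxyphenyl group at C3'. There are four stereocentres, C2, C3, C2' and C3', all S, with the two aryl groups trans in each ring; no ring links the two pairs, so their relative configuration has to come from absolute control of each. Sensitive groups are the nine free phenols, the electron-rich stilbene (acid, oxidants, light) and the benzylic bonds C2–O1 and C2'–O1', each next to an aryl group with ortho and para oxygen, which ionise in acid. That lability is also useful: C2 and C2' can be equilibrated to trans through the benzylic cation, whereas C3 and C3' cannot, so C3 and C3' must be set by a reagent. The hard points are the arene carbons C3a and C3a' flanked by two oxygens, the 3,5-dioxygenated aryl groups at C3 and C3' (not accessible by Friedel–Crafts chemistry) and the convergent union of two large halves with control of C3. The strategy rests on the C2–C3 unit of the outer ring: C2 (bearing O1 and C7') and C3 (bearing C3a and the 3,5-dihydroxyphenyl group) are the two carbons of a former (E)-alkene with boron on C2, so C7' and C3a can be delivered separately.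

## Retrosynthetic reasoning

31 ⇒ 30. Only eight O–CH3 bonds are cut. Methyl is the one phenol protection indifferent to aryllithium reagents, a rhodium carbene, peroxide and protic acid, all of which lie upstream. The price is a Lewis-acidic ether cleavage as the last step, which must remove eight groups without permanently opening the two benzylic C–O bonds.

30 ⇒ 28 (through 29). The outer ring is opened at O1–C2 and not at a C–C bond, because this bond forms readily once C2 is a benzylic cation: C2 sits on an arene with an ortho ring oxygen and a para methoxy group. In alcohol 28 the two oxygens flanking C3a are MOM ethers. Acid unmasks them (29), ionises C2–OH, and either phenol closes the ring trans to the C3 aryl group. The gain is that the configuration of C2 in 28 is irrelevant; the forward step only has to preserve C3.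

28 ⇒ 27. The C2–O bond is exchanged for a C2–B bond. Boronic ester oxidation proceeds with retention and tolerates the rest of the molecule, and boron on C2 is exactly what the next disconnection leaves behind.

27 ⇒ 11 + 24 + 19. Two bonds are cut at once, C2–C7' and C3–C3a. They are the bonds at the two carbons of an (E)-alkenyl boronate: forward, an aryl group migrates from boron to C2 while a palladium-bound aryl group is delivered to C3 (three-component conjunctive cross-coupling). The pieces are:
- bromide 11, the inner dihydrobenzofuran and source of the migrating aryllithium;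
- styrenyl boronate 24, which supplies C2, C3 and the 3,5-dimethoxyphenyl group;
- triflate 19, which supplies C3a with its two flanking oxygens and the stilbene arm.

No other cut gives both convergent union and catalyst control of C3, the one outer-ring centre that cannot be corrected later. Cutting C2–C7' alone would make C3 an enolisable, doubly benzylic carbon next to a carbonyl group, whose configuration would not hold. Cutting C3–C3a alone has no stereocontrolled forward reaction at a carbon flanked by two oxygens. The forward step must beat direct Suzuki coupling (hence the hindered diol 21 on boron) and tolerate two ortho substituents on the triflate.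

11 ⇒ 10 ⇒ 8 (through 9) ⇒ 7 ⇒ 6 ⇒ 4 + 5; 4 ⇒ 2 + 3; 2 ⇒ 1. Bromide 11 is the trans isomer of 10 and arises from it by acid equilibration at C2', the same cation logic as for the outer ring. 10 is cut at C2'–C3': forward, a diaryl carbene centred on C3' inserts into a C–H bond of the benzylic O–CH2 group under chiral dirhodium catalysis, closing the ring and setting C3'. The carbene comes from hydrazone 8 through diazo compound 9, the hydrazone from ketone 7, and 7 from alcohol 6, the adduct of Grignard reagent 5 and aldehyde 4. 4 is the ether of salicylaldehyde 2 with alcohol 3, and 2 comes from ortho-formylation of bromophenol 1. In 1 the bromine at the future C7' and the correct methyl ether are already in place and only one ortho position is free. The bromine is carried from the start because a late electrophilic bromination would go to the 3,5-dimethoxyphenyl ring.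

19 ⇒ 18 ⇒ 15 ⇒ 13 + 14; 13 ⇒ 12. Triflate 19 comes from phenol 18 (O–S bond). The phenol oxygen is introduced at the carbon between the two MOM ethers of stilbene 15, the most acidic arene position, by lithiation (16), borylation (17) and oxidation. This is shorter than differentiating the oxygens of a trioxygenated arene. 15 is cut at the double bond into aldehyde 13 and phosphonate 14, which give the (E)-alkene, and 13 is the bis-MOM ether of 12.

24 ⇒ 22 + 21; 21 ⇒ 20. Boronate 24 is cut at its B–O bonds into diol 21 and an (E)-alkenylboron unit, and the latter into alkyne 22: syn hydroboration gives catechol ester 23, whose diol is exchanged for 21. Diol 21 is cut at its two C–CH3 bonds back to diketone 20.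

## Alternatives that were turned down

Alternative 1: de novo construction of the benzene ring of the inner dihydrobenzofuran.
- Disconnection: the ring bonds C7a'–C3a', C4'–C5' and C7a'–C7' (with C5'–C6').
- Forward key step: photolysis of diazo ketone A1 (Wolff rearrangement) in the presence of siloxyalkyne A2 leads, by [2+2] addition, four-electron ring opening and six-electron ring closure, to the tetrasubstituted phenol A3. A3 has 7a'-OH free, 4'-O silylated and an ester at C7'.
- For it: the mechanism fixes the substitution pattern, the two oxygens emerge differentiated, and the side chain with C2' and C3' is carried in complete.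
- Against it: A2 must already hold both stereocentres, and C3' in A2 is propargylic as well as benzylic, so it is easily lost by isomerisation towards the allene. The photochemical step runs in the presence of two electron-rich arenes. After A3 the inner ring is still open, the C7' ester is at the wrong oxidation level for union with the other half, and the outer C2–C3 unit is not addressed.
- Comparison: on regiochemical certainty of the inner arene this plan is stronger than the chosen one, which relies on the ortho-selectivity of one formylation. The chosen route answers with a purchasable arene (1) in which only one position can react, and spends its key step on the hard bond set C2–C7'/C3–C3a. In step count the alternative is clearly longer.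

Alternative 2: de novo construction of the outer resorcinol ring.
- Disconnection: C3a–C7a and C4–C5.
- Forward key step: pyridazine A4 is tethered through O1, C2 and C3 to an alkynyl boronate. On heating it undergoes intramolecular [4+2] addition across the alkyne (pyridazine C3 and C6 as diene termini) and extrudes its two nitrogen atoms. This gives A5: benzene ring and dihydrofuran ring at once, with boron at C4 as a latent hydroxyl.
- For it: the crowded carbon C3a is made by cycloaddition and not by coupling, so the two-ortho-substituent problem of the chosen key step disappears. The tether fixes the regiochemistry.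
- Against it: the tether must already contain C2 and C3 in the right configuration, as a pyridazinyl ether at a readily ionised benzylic carbon and a propargylic, doubly activated C3–H. The C2–C3 problem is therefore presupposed, not solved. Pyridazines are sluggish dienes, the alkoxy group makes this one more electron-rich, and an alkynyl boronate is not an activated dienophile. High temperatures are therefore expected, at which the benzylic ether, the propargylic centre and the stilbene are all at risk.
- Comparison: on the steric issue at C3a this alternative is stronger. The chosen strategy offers instead creation of C3 under catalyst control in the step that joins the halves, at moderate temperature, with no stereodefined propargylic ether to prepare. The alternative is longer because of the synthesis of A4.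

Key step: step 14

Remark on the chemistry: in step 6 Rh2(PTAD)4 is used as the enantiomer that delivers the drawn configuration, and the cis isomer is assumed to be the kinetic product (if the trans isomer forms directly, step 7 falls away). The sense of induction of (Rp,Rp)-MandyPhos in step 14 on these substrates is assumed by analogy with related cases; if it is opposite, the mirror-image catalyst is used and nothing else changes.

## Route

Step 1
Reactants: 1 2-bromo-5-methoxyphenol
Product: 2 3-bromo-2-hydroxy-6-methoxybenzaldehyde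
Conditions: MgCl2, Et3N, (CH2O)n, MeCN, reflux; aq. HCl work-up
Reagents that add atoms: paraformaldehyde (formaldehyde), C=O
Why: Magnesium-mediated ortho-formylation of phenols (Casnati–Skattebøl): the magnesium phenoxide delivers formaldehyde only to a carbon ortho to oxygen, and since C2 carries bromine the only free ortho position is C6, between OH and OMe. The aldehyde oxidation level is reached in the same pot by hydride transfer to a second formaldehyde.

Step 2
Reactants: 2 3-bromo-2-hydroxy-6-methoxybenzaldehyde; 3 2,4-dimethoxybenzyl alcohol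
Product: 4 3-bromo-2-[(2,4-dimethoxybenzyl)oxy]-6-methoxybenzaldehyde
Conditions: PPh3, DIAD, THF, 0 °C → rt
Reagents that add atoms: none
Why: Mitsunobu etherification of the acidic salicylaldehyde phenol with a primary benzylic alcohol. It places the future C2' (the benzylic CH2) and its aryl group on the oxygen that becomes O1'.

Step 3
Reactants: 4 3-bromo-2-[(2,4-dimethoxybenzyl)oxy]-6-methoxybenzaldehyde; 5 3,5-dimethoxyphenylmagnesium chloride
Product: 6 {3-bromo-2-[(2,4-dimethoxybenzyl)oxy]-6-methoxyphenyl}(3,5-dimethoxyphenyl)methanol (racemic)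
Conditions: THF, −78 → 0 °C; aq. NH4Cl
Reagents that add atoms: none
Why: 1,2-Addition of an aryl Grignard reagent to an aldehyde; the aryl bromide and the benzyl ether are inert at low temperature. The new carbinol centre is racemic and is removed in the next step.

Step 4
Reactants: 6 {3-bromo-2-[(2,4-dimethoxybenzyl)oxy]-6-methoxyphenyl}(3,5-dimethoxyphenyl)methanol
Product: 7 {3-bromo-2-[(2,4-dimethoxybenzyl)oxy]-6-methoxyphenyl}(3,5-dimethoxyphenyl)methanone
Conditions: Dess–Martin periodinane, CH2Cl2, 0 °C → rt
Reagents that add atoms: none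
Why: Dess–Martin oxidation of a secondary diaryl carbinol to the benzophenone under nearly neutral conditions that spare the acid-labile 2,4-dimethoxybenzyl ether.

Step 5
Reactants: 7 {3-bromo-2-[(2,4-dimethoxybenzyl)oxy]-6-methoxyphenyl}(3,5-dimethoxyphenyl)methanone
Product: 8 hydrazone of ketone 7 (E/Z mixture)
Conditions: N2H4·H2O (excess), AcOH (cat.), EtOH, 80 °C (sealed tube)
Reagents that add atoms: hydrazine hydrate (hydrazine), NN
Why: Condensation of a ketone with hydrazine to the N-unsubstituted hydrazone; the doubly ortho-substituted carbonyl is slow, hence excess hydrazine, acid catalysis and heat. The E/Z ratio is irrelevant because both isomers give the same diazo compound.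

Step 6
Reactants: 8 hydrazone of ketone 7
Product: 10 (2R,3S)-7-bromo-2-(2,4-dimethoxyphenyl)-3-(3,5-dimethoxyphenyl)-4-methoxy-2,3-dihydro-1-benzofuran (cis), via diaryldiazomethane 9 (not isolated)
Conditions: MnO2, CH2Cl2, 0 °C; filter; Rh2(PTAD)4 (1 mol%; enantiomer chosen for the configuration of 10), CH2Cl2, 0 °C → rt
Reagents that add atoms: none
Why: MnO2 dehydrogenates the hydrazone to the diaryldiazomethane, and the chiral dirhodium tetracarboxylate (PTAD = N-phthaloyl-1-adamantylglycinate) converts it into a donor/donor carbene that inserts into the hydridic O–CH2–aryl C–H bond (hydride transfer, then C–C closure to the five-membered ring), a known enantioselective route to 2,3-diaryl-2,3-dihydrobenzofurans. The catalyst sets C3' (S) and the cis isomer is the expected kinetic product. Insertion into the O–CH3 group on the other side should be far slower because that C–H bond is not benzylic.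

Step 7
Reactants: 10 (2R,3S)-7-bromo-2-(2,4-dimethoxyphenyl)-3-(3,5-dimethoxyphenyl)-4-methoxy-2,3-dihydro-1-benzofuran
Product: 11 (2S,3S)-7-bromo-2-(2,4-dimethoxyphenyl)-3-(3,5-dimethoxyphenyl)-4-methoxy-2,3-dihydro-1-benzofuran (trans)
Conditions: CF3CO2H (cat.), CH2Cl2, 0 °C → rt
Reagents that add atoms: none
Why: Acid-catalysed epimerisation at C2': reversible ionisation of the C2'–O1' bond gives a benzylic cation stabilised by the ortho and para methoxy groups, and re-closure gives the more stable trans isomer. C3' is not touched.

Step 8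
Reactants: 12 3,5-dihydroxybenzaldehyde
Product: 13 3,5-bis(methoxymethoxy)benzaldehyde
Conditions: MOMCl, i-Pr2NEt, CH2Cl2, 0 °C → rt
Reagents that add atoms: chloromethyl methyl ether, COCCl
Why: O-Alkylation of both phenols with chloromethyl methyl ether and a hindered amine base. The MOM ethers later direct the lithiation of step 10 and are removed by acid in step 16, separately from the methyl ethers.

Step 9
Reactants: 13 3,5-bis(methoxymethoxy)benzaldehyde; 14 diethyl (4-methoxybenzyl)phosphonate
Product: 15 1,3-bis(methoxymethoxy)-5-[(E)-2-(4-methoxyphenyl)ethenyl]benzene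
Conditions: KOt-Bu, THF, 0 °C → rt
Reagents that add atoms: none
Why: Horner–Wadsworth–Emmons olefination of an aromatic aldehyde with a benzylic phosphonate anion, which gives the (E)-stilbene with high selectivity.

Step 10
Reactants: 15 1,3-bis(methoxymethoxy)-5-[(E)-2-(4-methoxyphenyl)ethenyl]benzene
Product: 18 2,6-bis(methoxymethoxy)-4-[(E)-2-(4-methoxyphenyl)ethenyl]phenol, via aryllithium 16 (not isolated), via lithium aryltrimethoxyborate 17 (not isolated)
Conditions: n-BuLi, THF, −20 → 0 °C; B(OMe)3, −78 °C → rt; 30% H2O2, aq. NaOH, 0 °C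
Reagents that add atoms: hydrogen peroxide, OO; n-butyllithium, [Li]CCCC (lithium of 16 and 17 only); trimethyl borate, COB(OC)OC (boron and methoxy groups of 17 only)
Why: Directed ortho-metalation: the C–H bond flanked by two MOM ethers is by far the most acidic and is lithiated selectively. The aryllithium is trapped with trimethyl borate and the aryl–boron bond is oxidised to the phenol by aryl migration from boron to oxygen at the same carbon.

Step 11
Reactants: 18 2,6-bis(methoxymethoxy)-4-[(E)-2-(4-methoxyphenyl)ethenyl]phenol
Product: 19 2,6-bis(methoxymethoxy)-4-[(E)-2-(4-methoxyphenyl)ethenyl]phenyl trifluoromethanesulfonate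
Conditions: PhNTf2, Et3N, DMAP (cat.), CH2Cl2, rt → 40 °C
Reagents that add atoms: N-phenylbis(trifluoromethanesulfonimide), O=S(=O)(N(c1ccccc1)S(=O)(=O)C(F)(F)F)C(F)(F)F
Why: O-Sulfonylation of the phenol with a mild triflyl-transfer reagent that does not attack the MOM acetals or the stilbene. It gives the aryl triflate needed as the electrophile.

Step 12
Reactants: 20 acenaphthoquinone
Product: 21 cis-1,2-dimethyl-1,2-dihydroacenaphthylene-1,2-diol (meso; the mac diol)
Conditions: AlMe3, toluene, 0 °C → rt; aq. HCl
Reagents that add atoms: trimethylaluminium, C[Al](C)C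
Why: Double 1,2-addition of methyl from AlMe3 to the 1,2-diketone; the second addition occurs anti to the bulky aluminium alkoxide formed by the first, so the cis (meso) diol results. Only this isomer can form a five-membered cyclic boronate.

Step 13
Reactants: 22 1-ethynyl-3,5-dimethoxybenzene; 21 cis-1,2-dimethyl-1,2-dihydroacenaphthylene-1,2-diol
Product: 24 (E)-2-(3,5-dimethoxyphenyl)ethenylboronic acid cis-1,2-dimethylacenaphthylene-1,2-diyl ester [alkenyl–B(mac)], via alkenyl catechol boronate 23 (not isolated)
Conditions: catecholborane, THF, 70 °C; then 21, rt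
Reagents that add atoms: catecholborane, B1Oc2ccccc2O1 (boron of 23 and 24; the catechol oxygens only in 23)
Why: Uncatalysed syn hydroboration of a terminal arylalkyne with catecholborane places boron on the terminal carbon and gives the (E)-alkenyl boronate. Catechol boronates exchange readily with aliphatic 1,2-diols, so the hindered diol 21 displaces catechol.

Step 14
Reactants: 11 (2S,3S)-7-bromo-2-(2,4-dimethoxyphenyl)-3-(3,5-dimethoxyphenyl)-4-methoxy-2,3-dihydro-1-benzofuran; 24 alkenyl–B(mac) boronate; 19 2,6-bis(methoxymethoxy)-4-[(E)-2-(4-methoxyphenyl)ethenyl]phenyl trifluoromethanesulfonate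
Product: 27 B(mac) ester of (1S,2S)-2-{2,6-bis(methoxymethoxy)-4-[(E)-2-(4-methoxyphenyl)ethenyl]phenyl}-1-[(2S,3S)-2-(2,4-dimethoxyphenyl)-3-(3,5-dimethoxyphenyl)-4-methoxy-2,3-dihydro-1-benzofuran-7-yl]-2-(3,5-dimethoxyphenyl)ethylboronic acid, via aryllithium 25 (not isolated), via lithium boronate complex 26 (not isolated)
Conditions: 11, t-BuLi (2 equiv), THF, −78 °C; 24, −78 °C → rt; KOTf (2 equiv), Pd(OAc)2 (3 mol%), (Rp,Rp)-MandyPhos (3.6 mol%), 19, THF, 60 °C
Reagents that add atoms: tert-butyllithium, [Li]C(C)(C)C (lithium of 25 and 26 only)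
Why: Bromine–lithium exchange at C7' of 11 with two equivalents of t-BuLi gives aryllithium 25, which adds to the boron of 24 to give the tetracoordinate boronate 26; KOTf removes the bromide that would otherwise occupy the cationic palladium. Oxidative addition of triflate 19 to zerovalent palladium gives a cationic arylpalladium species that binds the alkene of 26; this triggers the 1,2-shift of the aryl group from boron to the α-carbon, anti to palladium (bond C2–C7'), and reductive elimination joins the palladium-bound aryl group to the β-carbon (bond C3–C3a). The closest known reaction is the enantioselective palladium/MandyPhos conjunctive cross-coupling of β-substituted alkenyl B(mac) boronate complexes with aryl triflates; the present triflate is more hindered than usual. No ring is closed in this step. C3 (S) is set by the chiral bisphosphine, which selects the alkene face to which palladium binds; C2 (S) follows from the (E)-geometry and the anti addition, and is in any case re-set in step 16. The step needs conjunctive coupling to win over direct Suzuki transmetalation and β-hydride elimination: the hindered mac diol shields the boronate oxygens, and the triflate keeps palladium cationic so that it binds the alkene. The carbon-bound aryl group migrates in preference to an oxygen ligand, and the stereocentres of 11 are remote from boron, so catalyst control should dominate.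

Step 15
Reactants: 27 B(mac) boronate from step 14
Product: 28 (1S,2S)-2-{2,6-bis(methoxymethoxy)-4-[(E)-2-(4-methoxyphenyl)ethenyl]phenyl}-1-[(2S,3S)-2-(2,4-dimethoxyphenyl)-3-(3,5-dimethoxyphenyl)-4-methoxy-2,3-dihydro-1-benzofuran-7-yl]-2-(3,5-dimethoxyphenyl)ethan-1-ol
Conditions: 30% H2O2, 3 M aq. NaOH, THF, 0 °C → rt
Reagents that add atoms: hydrogen peroxide, OO
Why: Oxidation of a secondary alkylboronic ester with basic hydrogen peroxide: hydroperoxide adds to boron and the alkyl group migrates from boron to oxygen with retention, so C2 keeps its configuration. The stilbene, MOM ethers and aryl ethers are inert under these conditions.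

Step 16
Reactants: 28 alcohol from step 15
Product: 30 (2S,3S)-2-[(2S,3S)-2-(2,4-dimethoxyphenyl)-3-(3,5-dimethoxyphenyl)-4-methoxy-2,3-dihydro-1-benzofuran-7-yl]-3-(3,5-dimethoxyphenyl)-6-[(E)-2-(4-methoxyphenyl)ethenyl]-2,3-dihydro-1-benzofuran-4-ol (octa-O-methyl gnetumontanin B), via triol 29 (not isolated)
Conditions: conc. HCl (5 equiv), MeOH/THF, 45 °C
Reagents that add atoms: none
Why: Acid cleaves the two MOM acetals (methanol takes up the formaldehyde unit as dimethoxymethane) and ionises the benzylic C2–OH, whose cation is stabilised by the ortho ring oxygen and the para methoxy group of the inner arene; a neighbouring phenol captures it to form the five-membered ring (acid-mediated dehydrative cyclisation of a 2-(2-hydroxyaryl)ethanol), the two phenols being equivalent. The trans ring should form because attack anti to the C3 aryl group is favoured and the closure is reversible, so C2 ends S whatever it was, while C3 keeps its configuration.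

Step 17
Reactants: 30 octa-O-methyl gnetumontanin B
Product: 31 gnetumontanin B
Conditions: BBr3 (excess), CH2Cl2, −78 °C → rt; MeOH/H2O quench
Reagents that add atoms: none
Why: Lewis-acid cleavage of aryl methyl ethers with BBr3 (bromide attacks the methyl group of the boron-bound ether), the usual last step for permethylated stilbene oligomers. No C–C bond or stereocentre is touched, and a transiently opened benzylic C–O bond should re-close to the trans ring on work-up.

## Compound list

1 | 2-bromo-5-methoxyphenol | COc1ccc(Br)c(O)c1 | starting material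
2 | 3-bromo-2-hydroxy-6-methoxybenzaldehyde | COc1ccc(Br)c(O)c1C=O | intermediate
3 | 2,4-dimethoxybenzyl alcohol | COc1ccc(CO)c(OC)c1 | starting material
4 | 3-bromo-2-[(2,4-dimethoxybenzyl)oxy]-6-methoxybenzaldehyde | COc1ccc(Br)c(OCc2ccc(OC)cc2OC)c1C=O | intermediate
5 | 3,5-dimethoxyphenylmagnesium chloride (THF solution) | COc1cc([Mg]Cl)cc(OC)c1 | starting material
6 | {3-bromo-2-[(2,4-dimethoxybenzyl)oxy]-6-methoxyphenyl}(3,5-dimethoxyphenyl)methanol, racemic | COc1ccc(Br)c(OCc2ccc(OC)cc2OC)c1C(O)c1cc(OC)cc(OC)c1 | intermediate
7 | {3-bromo-2-[(2,4-dimethoxybenzyl)oxy]-6-methoxyphenyl}(3,5-dimethoxyphenyl)methanone | COc1ccc(Br)c(OCc2ccc(OC)cc2OC)c1C(=O)c1cc(OC)cc(OC)c1 | intermediate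
8 | hydrazone of 7 (E/Z mixture) | COc1ccc(Br)c(OCc2ccc(OC)cc2OC)c1C(=NN)c1cc(OC)cc(OC)c1 | intermediate
9 | {3-bromo-2-[(2,4-dimethoxybenzyl)oxy]-6-methoxyphenyl}(3,5-dimethoxyphenyl)diazomethane | COc1ccc(Br)c(OCc2ccc(OC)cc2OC)c1C(=[N+]=[N-])c1cc(OC)cc(OC)c1 | intermediate (not isolated)
10 | (2R,3S)-7-bromo-2-(2,4-dimethoxyphenyl)-3-(3,5-dimethoxyphenyl)-4-methoxy-2,3-dihydro-1-benzofuran (cis) | Brc1ccc(OC)c2c1O[C@@H](c1ccc(OC)cc1OC)[C@H]2c1cc(OC)cc(OC)c1 | intermediate
11 | (2S,3S)-7-bromo-2-(2,4-dimethoxyphenyl)-3-(3,5-dimethoxyphenyl)-4-methoxy-2,3-dihydro-1-benzofuran (trans) | Brc1ccc(OC)c2c1O[C@H](c1ccc(OC)cc1OC)[C@H]2c1cc(OC)cc(OC)c1 | intermediate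
12 | 3,5-dihydroxybenzaldehyde | O=Cc1cc(O)cc(O)c1 | starting material
13 | 3,5-bis(methoxymethoxy)benzaldehyde | COCOc1cc(C=O)cc(OCOC)c1 | intermediate
14 | diethyl (4-methoxybenzyl)phosphonate | CCOP(=O)(Cc1ccc(OC)cc1)OCC | starting material
15 | 1,3-bis(methoxymethoxy)-5-[(E)-2-(4-methoxyphenyl)ethenyl]benzene | COCOc1cc(/C=C/c2ccc(OC)cc2)cc(OCOC)c1 | intermediate
16 | {2,6-bis(methoxymethoxy)-4-[(E)-2-(4-methoxyphenyl)ethenyl]phenyl}lithium | COCOc1cc(/C=C/c2ccc(OC)cc2)cc(OCOC)c1[Li] | intermediate (not isolated)
17 | lithium {2,6-bis(methoxymethoxy)-4-[(E)-2-(4-methoxyphenyl)ethenyl]phenyl}trimethoxyborate | [Li+].COCOc1cc(/C=C/c2ccc(OC)cc2)cc(OCOC)c1[B-](OC)(OC)OC | intermediate (not isolated)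
18 | 2,6-bis(methoxymethoxy)-4-[(E)-2-(4-methoxyphenyl)ethenyl]phenol | COCOc1cc(/C=C/c2ccc(OC)cc2)cc(OCOC)c1O | intermediate
19 | 2,6-bis(methoxymethoxy)-4-[(E)-2-(4-methoxyphenyl)ethenyl]phenyl trifluoromethanesulfonate | COCOc1cc(/C=C/c2ccc(OC)cc2)cc(OCOC)c1OS(=O)(=O)C(F)(F)F | intermediate
20 | acenaphthoquinone | O=C1C(=O)c2cccc3cccc1c23 | starting material
21 | cis-1,2-dimethyl-1,2-dihydroacenaphthylene-1,2-diol (meso, mac diol) | C[C@@]1(O)c2cccc3cccc(c23)[C@]1(C)O | intermediate
22 | 1-ethynyl-3,5-dimethoxybenzene | COc1cc(C#C)cc(OC)c1 | starting material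
23 | 2-[(E)-2-(3,5-dimethoxyphenyl)ethenyl]-1,3,2-benzodioxaborole | COc1cc(/C=C/B2Oc3ccccc3O2)cc(OC)c1 | intermediate (not isolated)
24 | (E)-2-(3,5-dimethoxyphenyl)ethenylboronic acid cis-1,2-dimethylacenaphthylene-1,2-diyl ester, alkenyl–B(mac) | COc1cc(/C=C/B2O[C@]3(C)c4cccc5cccc(c45)[C@]3(C)O2)cc(OC)c1 | intermediate
25 | [(2S,3S)-2-(2,4-dimethoxyphenyl)-3-(3,5-dimethoxyphenyl)-4-methoxy-2,3-dihydro-1-benzofuran-7-yl]lithium | [Li]c1ccc(OC)c2c1O[C@H](c1ccc(OC)cc1OC)[C@H]2c1cc(OC)cc(OC)c1 | intermediate (not isolated)
26 | lithium boronate complex of 24 with the aryl group of 25 on boron | COc1cc(/C=C/[B-]2(c3ccc(OC)c4c3O[C@H](c3ccc(OC)cc3OC)[C@H]4c3cc(OC)cc(OC)c3)O[C@]3(C)c4cccc5cccc(c45)[C@]3(C)O2)cc(OC)c1.[Li+] | intermediate (not isolated)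
27 | B(mac) ester of (1S,2S)-2-{2,6-bis(methoxymethoxy)-4-[(E)-2-(4-methoxyphenyl)ethenyl]phenyl}-1-[(2S,3S)-2-(2,4-dimethoxyphenyl)-3-(3,5-dimethoxyphenyl)-4-methoxy-2,3-dihydro-1-benzofuran-7-yl]-2-(3,5-dimethoxyphenyl)ethylboronic acid | B1(O[C@]2(C)c3cccc4cccc(c34)[C@]2(C)O1)[C@H](c1ccc(OC)c2c1O[C@H](c1ccc(OC)cc1OC)[C@H]2c1cc(OC)cc(OC)c1)[C@H](c1c(OCOC)cc(/C=C/c2ccc(OC)cc2)cc1OCOC)c1cc(OC)cc(OC)c1 | intermediate
28 | (1S,2S)-2-{2,6-bis(methoxymethoxy)-4-[(E)-2-(4-methoxyphenyl)ethenyl]phenyl}-1-[(2S,3S)-2-(2,4-dimethoxyphenyl)-3-(3,5-dimethoxyphenyl)-4-methoxy-2,3-dihydro-1-benzofuran-7-yl]-2-(3,5-dimethoxyphenyl)ethan-1-ol | O[C@H](c1ccc(OC)c2c1O[C@H](c1ccc(OC)cc1OC)[C@H]2c1cc(OC)cc(OC)c1)[C@H](c1c(OCOC)cc(/C=C/c2ccc(OC)cc2)cc1OCOC)c1cc(OC)cc(OC)c1 | intermediate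
29 | 2-{(1S,2S)-2-[(2S,3S)-2-(2,4-dimethoxyphenyl)-3-(3,5-dimethoxyphenyl)-4-methoxy-2,3-dihydro-1-benzofuran-7-yl]-1-(3,5-dimethoxyphenyl)-2-hydroxyethyl}-5-[(E)-2-(4-methoxyphenyl)ethenyl]benzene-1,3-diol | O[C@H](c1ccc(OC)c2c1O[C@H](c1ccc(OC)cc1OC)[C@H]2c1cc(OC)cc(OC)c1)[C@H](c1c(O)cc(/C=C/c2ccc(OC)cc2)cc1O)c1cc(OC)cc(OC)c1 | intermediate (not isolated)
30 | (2S,3S)-2-[(2S,3S)-2-(2,4-dimethoxyphenyl)-3-(3,5-dimethoxyphenyl)-4-methoxy-2,3-dihydro-1-benzofuran-7-yl]-3-(3,5-dimethoxyphenyl)-6-[(E)-2-(4-methoxyphenyl)ethenyl]-2,3-dihydro-1-benzofuran-4-ol (octa-O-methyl gnetumontanin B) | COc1ccc(/C=C/c2cc(O)c3c(c2)O[C@H](c2ccc(OC)c4c2O[C@H](c2ccc(OC)cc2OC)[C@H]4c2cc(OC)cc(OC)c2)[C@H]3c2cc(OC)cc(OC)c2)cc1 | intermediate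
31 | gnetumontanin B, (2S,3S)-2-[(2S,3S)-2-(2,4-dihydroxyphenyl)-3-(3,5-dihydroxyphenyl)-4-hydroxy-2,3-dihydro-1-benzofuran-7-yl]-3-(3,5-dihydroxyphenyl)-6-[(E)-2-(4-hydroxyphenyl)ethenyl]-2,3-dihydro-1-benzofuran-4-ol | Oc1ccc(/C=C/c2cc(O)c3c(c2)O[C@H](c2ccc(O)c4c2O[C@H](c2ccc(O)cc2O)[C@H]4c2cc(O)cc(O)c2)[C@H]3c2cc(O)cc(O)c2)cc1 | target

## Step count and uncertain steps

Total: 17 steps. Longest linear sequence: 11 steps (steps 1–7, then 14–17). The triflate branch has 4 steps (8–11) and the boronate branch 2 (12–13).

**Step 14 (key step).** Most likely to go wrong: with two ortho substituents on the palladium-bound aryl group, alkene binding and above all reductive elimination are slowed. Direct boron-to-palladium transfer of the alkenyl group (Suzuki-type coupling), β-hydride elimination from the benzylic alkylpalladium intermediate or protonolysis of the boronate complex can then take over. Incomplete face selection on a β-aryl alkene and proton transfer from C2'–H to the aryllithium before it reaches boron are secondary risks.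

Fallback, setting out from 11 and 15 and returning at 30:
- Bromine–lithium exchange on 11 and quenching with DMF give (2S,3S)-2-(2,4-dimethoxyphenyl)-3-(3,5-dimethoxyphenyl)-4-methoxy-2,3-dihydro-1-benzofuran-7-carbaldehyde F1.
- Aryllithium 16, made from 15 as in step 10, is alkylated with 3,5-dimethoxybenzyl bromide to the diarylmethane 2-(3,5-dimethoxybenzyl)-1,3-bis(methoxymethoxy)-5-[(E)-2-(4-methoxyphenyl)ethenyl]benzene F2.
- Lateral lithiation of F2 at the doubly benzylic CH2 (s-BuLi, THF, −78 °C), directed by the two flanking MOM ethers, and addition to F1 give the alcohol of 28 as a mixture of its four diastereomers at the two new centres F3.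
- Step 16 applied to this mixture re-sets C2 trans to C3 and gives 30 together with its (2R,3R) diastereomer F4. The two are diastereomers and are separated by chromatography; 30 rejoins the route.

This gives up catalyst control of C3 but uses only carbonyl addition chemistry.

**Step 6 (with step 5, which feeds it).** Most likely to go wrong: hydrazone formation at a benzophenone with both ortho positions occupied is slow. The crowded carbene may dimerise or form the azine instead of inserting, or insert with lower enantioselectivity than less substituted cases.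

Fallback, setting out from 7 and returning at 11:
- A strong non-nucleophilic base (phosphazene base P4-t-Bu, or KN(SiMe3)2) deprotonates the O–CH2–aryl group of 7, which adds to the ketone and dehydrates to 7-bromo-2-(2,4-dimethoxyphenyl)-3-(3,5-dimethoxyphenyl)-4-methoxy-1-benzofuran F5.
- Ionic hydrogenation (Et3SiH, CF3CO2H) reduces F5 through the C2' cation to the racemic trans-dihydrobenzofuran, that is 11 and its enantiomer (2R,3R)-7-bromo-2-(2,4-dimethoxyphenyl)-3-(3,5-dimethoxyphenyl)-4-methoxy-2,3-dihydro-1-benzofuran F6.
- Chromatography on a chiral stationary phase gives 11.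

**Step 16.** Most likely to go wrong: the C2 cation forms before the phenols are unmasked. It can then lose the doubly benzylic C3–H (elimination to a triarylethylene and re-protonation) or undergo a hydride shift, which erodes the C3 configuration. The stilbene can also react with acid or with the released formaldehyde unit.

Fallback, setting out from 27 and returning at 29 and then 30:
- The MOM groups are removed first, at the boronate stage where C2 cannot ionise (HCl, MeOH/THF, rt). This gives the B(mac) ester of (1S,2S)-2-{2,6-dihydroxy-4-[(E)-2-(4-methoxyphenyl)ethenyl]phenyl}-1-[(2S,3S)-2-(2,4-dimethoxyphenyl)-3-(3,5-dimethoxyphenyl)-4-methoxy-2,3-dihydro-1-benzofuran-7-yl]-2-(3,5-dimethoxyphenyl)ethylboronic acid F7.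
- Oxidation as in step 15 gives 29, now isolated.
- 29 is closed to 30 with a weak acid (pyridinium p-toluenesulfonate, CH2Cl2, 0 °C), so that capture by the phenol already in place outruns elimination.

**Step 10.** Most likely to go wrong: n-BuLi adds across the stilbene double bond or lithiates next to only one MOM group, and the electron-rich phenoxide is over-oxidised by peroxide.

Fallback, setting out from 13 and returning at 19, with the oxygen introduced before the alkene exists:
- NaBH4 reduction of 13 gives [3,5-bis(methoxymethoxy)phenyl]methanol F8.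
- n-BuLi (2.2 equiv), then B(OMe)3 and H2O2, give 4-(hydroxymethyl)-2,6-bis(methoxymethoxy)phenol F9.
- Selective triflation of the phenol (PhNTf2, K2CO3) gives 4-(hydroxymethyl)-2,6-bis(methoxymethoxy)phenyl trifluoromethanesulfonate F10.
- MnO2 oxidation gives 4-formyl-2,6-bis(methoxymethoxy)phenyl trifluoromethanesulfonate F11.
- Olefination with 14 (NaH, THF) gives 19.

**Step 17.** Most likely to go wrong: cleavage of eight ethers is incomplete. The Lewis acid opens the benzylic C–O bonds and elimination follows. HBr adds to or oligomerises the stilbene. The air-sensitive polyphenol is lost on isolation.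

Fallback, setting out from 30 and returning at 31:
- The ethers are cleaved with BCl3/n-Bu4NI (−78 → 0 °C), where iodide is the nucleophile and a lower temperature suffices.
- The crude phenols are acetylated in the same flask (Ac2O, pyridine) to nona-O-acetyl gnetumontanin B F12, which is purified.
- The acetates are removed with K2CO3 in MeOH at 0 °C under argon, giving 31 without handling the crude free polyphenol.

## Further compounds

F1 | step 14 | (2S,3S)-2-(2,4-dimethoxyphenyl)-3-(3,5-dimethoxyphenyl)-4-methoxy-2,3-dihydro-1-benzofuran-7-carbaldehyde | O=Cc1ccc(OC)c2c1O[C@H](c1ccc(OC)cc1OC)[C@H]2c1cc(OC)cc(OC)c1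
F2 | step 14 | 2-(3,5-dimethoxybenzyl)-1,3-bis(methoxymethoxy)-5-[(E)-2-(4-methoxyphenyl)ethenyl]benzene | COCOc1cc(/C=C/c2ccc(OC)cc2)cc(OCOC)c1Cc1cc(OC)cc(OC)c1
F3 | step 14 | alcohol of 28 as the mixture of its four diastereomers at C1 and C2 of the ethanol chain (inner ring 2S,3S) | OC(c1ccc(OC)c2c1O[C@H](c1ccc(OC)cc1OC)[C@H]2c1cc(OC)cc(OC)c1)C(c1c(OCOC)cc(/C=C/c2ccc(OC)cc2)cc1OCOC)c1cc(OC)cc(OC)c1
F4 | step 14 | (2R,3R)-2-[(2S,3S)-2-(2,4-dimethoxyphenyl)-3-(3,5-dimethoxyphenyl)-4-methoxy-2,3-dihydro-1-benzofuran-7-yl]-3-(3,5-dimethoxyphenyl)-6-[(E)-2-(4-methoxyphenyl)ethenyl]-2,3-dihydro-1-benzofuran-4-ol | COc1ccc(/C=C/c2cc(O)c3c(c2)O[C@@H](c2ccc(OC)c4c2O[C@H](c2ccc(OC)cc2OC)[C@H]4c2cc(OC)cc(OC)c2)[C@@H]3c2cc(OC)cc(OC)c2)cc1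
F5 | step 6 | 7-bromo-2-(2,4-dimethoxyphenyl)-3-(3,5-dimethoxyphenyl)-4-methoxy-1-benzofuran | COc1ccc(Br)c2oc(-c3ccc(OC)cc3OC)c(-c3cc(OC)cc(OC)c3)c12
F6 | step 6 | (2R,3R)-7-bromo-2-(2,4-dimethoxyphenyl)-3-(3,5-dimethoxyphenyl)-4-methoxy-2,3-dihydro-1-benzofuran | Brc1ccc(OC)c2c1O[C@@H](c1ccc(OC)cc1OC)[C@@H]2c1cc(OC)cc(OC)c1
F7 | step 16 | B(mac) ester of (1S,2S)-2-{2,6-dihydroxy-4-[(E)-2-(4-methoxyphenyl)ethenyl]phenyl}-1-[(2S,3S)-2-(2,4-dimethoxyphenyl)-3-(3,5-dimethoxyphenyl)-4-methoxy-2,3-dihydro-1-benzofuran-7-yl]-2-(3,5-dimethoxyphenyl)ethylboronic acid | B1(O[C@]2(C)c3cccc4cccc(c34)[C@]2(C)O1)[C@H](c1ccc(OC)c2c1O[C@H](c1ccc(OC)cc1OC)[C@H]2c1cc(OC)cc(OC)c1)[C@H](c1c(O)cc(/C=C/c2ccc(OC)cc2)cc1O)c1cc(OC)cc(OC)c1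
F8 | step 10 | [3,5-bis(methoxymethoxy)phenyl]methanol | COCOc1cc(CO)cc(OCOC)c1
F9 | step 10 | 4-(hydroxymethyl)-2,6-bis(methoxymethoxy)phenol | COCOc1cc(CO)cc(OCOC)c1O
F10 | step 10 | 4-(hydroxymethyl)-2,6-bis(methoxymethoxy)phenyl trifluoromethanesulfonate | COCOc1cc(CO)cc(OCOC)c1OS(=O)(=O)C(F)(F)F
F11 | step 10 | 4-formyl-2,6-bis(methoxymethoxy)phenyl trifluoromethanesulfonate | COCOc1cc(C=O)cc(OCOC)c1OS(=O)(=O)C(F)(F)F
F12 | step 17 | nona-O-acetyl gnetumontanin B | CC(=O)Oc1ccc(/C=C/c2cc(OC(C)=O)c3c(c2)O[C@H](c2ccc(OC(C)=O)c4c2O[C@H](c2ccc(OC(C)=O)cc2OC(C)=O)[C@H]4c2cc(OC(C)=O)cc(OC(C)=O)c2)[C@H]3c2cc(OC(C)=O)cc(OC(C)=O)c2)cc1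
A1 | alternative 1 | methyl (E)-5-diazo-4-oxopent-2-enoate | COC(=O)/C=C/C(=O)C=[N+]=[N-]
A2 | alternative 1 | {[(3S,4S)-4-(2,4-dimethoxyphenyl)-3-(3,5-dimethoxyphenyl)-4-methoxybut-1-yn-1-yl]oxy}triisopropylsilane | CC(C)[Si](OC#C[C@H](c1cc(OC)cc(OC)c1)[C@H](OC)c1ccc(OC)cc1OC)(C(C)C)C(C)C
A3 | alternative 1 | methyl 3-[(1S,2S)-2-(2,4-dimethoxyphenyl)-1-(3,5-dimethoxyphenyl)-2-methoxyethyl]-2-hydroxy-4-[(triisopropylsilyl)oxy]benzoate | COC(=O)c1ccc(O[Si](C(C)C)(C(C)C)C(C)C)c([C@H](c2cc(OC)cc(OC)c2)[C@H](OC)c2ccc(OC)cc2OC)c1O
A4 | alternative 2 | 3-{[(1S,2S)-1-[(2S,3S)-2-(2,4-dimethoxyphenyl)-3-(3,5-dimethoxyphenyl)-4-methoxy-2,3-dihydro-1-benzofuran-7-yl]-2-(3,5-dimethoxyphenyl)-4-(4,4,5,5-tetramethyl-1,3,2-dioxaborolan-2-yl)but-3-yn-1-yl]oxy}-5-[(E)-2-(4-methoxyphenyl)ethenyl]pyridazine | COc1ccc(/C=C/c2cnnc(O[C@H](c3ccc(OC)c4c3O[C@H](c3ccc(OC)cc3OC)[C@H]4c3cc(OC)cc(OC)c3)[C@H](C#CB3OC(C)(C)C(C)(C)O3)c3cc(OC)cc(OC)c3)c2)cc1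
A5 | alternative 2 | octa-O-methyl gnetumontanin B skeleton with a pinacol boronate at C4 in place of 4-OH | COc1ccc(/C=C/c2cc(B5OC(C)(C)C(C)(C)O5)c3c(c2)O[C@H](c2ccc(OC)c4c2O[C@H](c2ccc(OC)cc2OC)[C@H]4c2cc(OC)cc(OC)c2)[C@H]3c2cc(OC)cc(OC)c2)cc1
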